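## Structural features

The target is a cis-fused bicyclo[5.3.0]decane of the daucane type in which a cyclopentane (C1–C5) and a cycloheptane (C1, C5–C10) share the C1–C5 bond; the numbering used throughout is C1 quaternary angular carbon (methyl), C2 CHOH, C3 CH2, C4 tertiary carbinol carrying the isopropyl group, C5 ring-fusion CH, C6 CH–O (angelate), C7 CH2, C8 (methyl) and C9 epoxide carbons, C10 CH–O (angelate). All eight stereocentres (1S,2S,4R,5S,6S,8S,9R,10R) are clustered: C1 is flanked by C2, C5 and C10, C5 by C4 and C6, and C8/C9 adjoin C10. With α defined as the face that carries the C1 methyl group (a local convention), H5, the C2 hydroxyl, the C4 isopropyl group and the C6 ester are α, while the C4 hydroxyl, the C10 ester and the epoxide are β. Hence O2 is trans to O4 on the five-membered ring, O4 lies on the β face of the C6 position, and the epoxide is syn to O10. The fragile groups are the two angelates (Z to E isomerisation), the trisubstituted epoxide (acid) and the tertiary C4 alcohol, which becomes a retro-aldol and dehydration liability whenever C2 or C6 is a carbonyl. The real difficulty is the quaternary C1 inside the cis 5–7 junction with three stereogenic neighbours, together with the differentiation of three secondary hydroxyls (O2 free, O6 and O10 acylated). The key step exploits the seven-membered ring: C7 is its only methylene and lies between the oxygenated C6 and the methyl-bearing C8. If the epoxide is read as a C8=C9 alkene and the C6 oxygen as a heteroatom on a C5=C6 alkene, the ring is a cyclohepta-1,4-diene whose sp3 atoms C10 and C1 are joined by exactly the bond that a Cope rearrangement of a cis-divinylcyclopropane (C6–C7–C8) forms.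

## Logic of the disconnections

**29 to 28.** The benzylic C–O bond of the ether on O2 is cut. O2 must stay blocked while O6 and O10 are acylated, so its unmasking is the last operation. The gain is that the three secondary hydroxyls are told apart. The forward step must be neutral and must spare two angelates, the epoxide and the tertiary alcohol.

**28 to 27 + 24.** The acyl C–O bond at O10 is cut. This ester sits on a neopentyl carbinol next to the epoxide and is the more isomerisation-prone to install, so it is placed as late as possible. Five carbons are removed. The forward step must acylate a hindered alcohol without Z to E isomerisation and without opening the epoxide.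

**27 to 26.** The two epoxide C–O bonds are cut. The 10β-hydroxyl is allylic to C8=C9 and on the face on which the oxygen is needed, so a hydroxyl-directed epoxidation sets C8 and C9 together. The forward step needs O10 as the only free hydroxyl near the alkene and no other electron-rich alkene or sulfide.

**26 to 25.** The O10–Si bond is cut. Keeping O10 silylated until O6 carries its ester differentiates O6 from O10 by the order of unmasking. The forward step must remove a hindered silyl ether without touching the ester at O6.

**25 to 23 + 24.** The acyl C–O bond at O6 is cut. At this stage O6 is the only free secondary hydroxyl, so no selectivity problem arises. Five carbons are removed. The forward step must leave the tertiary O4 and the alkene geometry of the acid untouched.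

**23 to 22 to 21.** The C6–H bond, the C5–H bond and the C6=O bond are addressed. The 6α-carbinol comes from a C6 ketone by hydride delivery from the β-hydroxyl on C4, H5 is set by equilibration next to that ketone, and the ketone is the hydrolysis product of a vinyl sulfide. Two stereocentres are removed. The forward steps require that the cis-fused ketone is the thermodynamic C5 epimer and that the C4 hydroxyl is free.

**21 to 20 to 19.** The O2–benzyl bond and the C2–H bond are cut. The 2α-carbinol comes from the C2 ketone by the same C4-hydroxyl-delivered hydride and is protected before C6 is unmasked. The two carbonyls that flank C4 are thus handled one after the other. The forward steps need a directed reduction across the five-membered ring and an etherification that leaves the tertiary hydroxyl free.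

**19 to 18 (key).** C1–C10 is cut and C6–C8 is re-formed. In one sentence: a thermal Cope rearrangement of the cis-divinylcyclopropane array of 18 closes the seven-membered ring and creates the quaternary C1 and C10. The bicycle with three stereocentres becomes a monocyclic cyclopentenone with one stereocentre and a cyclopropane whose configuration is levelled. The forward step demands facial selectivity with respect to C4, an E enol ether, and convergence of all cyclopropane stereoisomers.

**18 to 14 + 8.** C5–C6 is cut. A sulfur-stabilised cyclopropyl anion adds to a carbonyl at C5, and transposition of a vinylogous ester returns the C2 carbonyl. Two fragments of similar size result. The demand is that C5 is the only free carbonyl of 8.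

**8 to 7 to 6 to 5 to 2 + 3, and 2 to 1.** The enol ether C–O bond, the C1–C5 bond (Claisen), the C2 oxygen (alkyne hydration), the C3–C4 bond (enolate alkylation) and the acetal are cut. The only stereocentre that is bought (C4, from 1) is regenerated with retention in the alkylation. The demand is an alkylation anti to the acetal substituent and a regioselective hydration.

**14 to 12 to 10 + 11, and 10 to 9.** The C6–S bond, the C6–C7 and C6–C8 bonds (carbene addition) and the O–Si bond are cut. The fragment is reduced to a four-carbon enal and a one-carbon carbene source. The carbene must add to the 1,1-disubstituted alkene of 10, and the enol ether must be E.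

## Other disconnections considered

Alternative 1: Cut C8=C9 and close the seven-membered ring by ring-closing metathesis of diene A1 under ruthenium alkylidene catalysis to give cycloheptene A2 (the first plan that comes to mind). The metathesis forms no stereocentre and no σ-bond of the congested core. A1 already contains the quaternary C1 and its four stereogenic neighbours (C2, C5, C6, C10), each of which would need its own controlled C–C or C–O bond formation on a cyclopentane. A trisubstituted alkene next to the neopentyl C10 is also a slow metathesis case. The difficulty is moved into the precursor, not removed.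

Alternative 2: Chiral-pool ring remodelling. Cleave the ring alkene of the terpene alcohol A3 and re-close by aldol condensation to cyclopentenecarbaldehyde A4, which maps C1–C6 with the C4 carbinol in place. C7–C10 would be attached by 1,2-addition at C6 and conjugate addition at C1. The mapping is attractive, but C2 arrives as an unactivated methylene with no handle for the 2α-hydroxyl. The quaternary C1 would have to be made by conjugate addition to a β,β-disubstituted enal flanked by the quaternary C4. Neither C1 nor C10 is controlled by a concerted event.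

Alternative 3: Diels–Alder reaction of cyclopentenone A5 with diene 10 to give the cis-hydrindenone A6, followed by one-carbon ring expansion. The cycloaddition would set C1, C5 and C10 and place C8=C9 correctly in one step. The ring is one carbon short, however, and the missing atom is the oxygenated C6, which would have to be inserted into the unactivated C5–C7 σ-bond. The only carbonyl (C2) is in the other ring, so no ketone-homologation logic applies. The chosen Cope route uses the same four-carbon unit 10 and delivers the seven-membered ring directly.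

Key step: step 10

Remark on the chemistry: the SMILES fixes a cis ring fusion (C1 methyl and H5 on the same face) and Z (angelate) esters, and the route is designed for exactly this stereoisomer; the bicyclic compounds are named on the daucane skeleton with the numbering and the α/β convention defined under "Structural features".

## Steps

Step 1
Reactants: 1 (R)-2-hydroxy-3-methylbutanoic acid
Product: 2 (2R,5R)-2-tert-butyl-5-(propan-2-yl)-1,3-dioxolan-4-one
Conditions: t-BuCHO, TsOH·H2O (cat.), H2SO4 (cat.), pentane, reflux, Dean–Stark
Reagents that add atoms: pivalaldehyde, CC(C)(C)C=O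
Why: Acid-catalysed acetalisation of the α-hydroxy acid; the cis-dioxolanone is the thermodynamic isomer and its acetal centre stores the configuration of the future C4 (self-regeneration of stereocentres).

Step 2
Reactants: 2 (2R,5R)-2-tert-butyl-5-(propan-2-yl)-1,3-dioxolan-4-one; 3 1-bromobut-2-yne
Product: 5 (2R,5R)-5-(but-2-yn-1-yl)-2-tert-butyl-5-(propan-2-yl)-1,3-dioxolan-4-one, via lithium enolate 4 (not isolated)
Conditions: LiN(iPr)2, THF, −78 °C; then 3, −78 to −30 °C
Reagents that add atoms: none
Why: Enolate alkylation with a reactive propargylic bromide; the electrophile enters anti to the tert-butyl group, so the C3–C4 bond replaces the former C–H with overall retention and the quaternary carbinol centre C4 is set.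

Step 3
Reactants: 5 (2R,5R)-5-(but-2-yn-1-yl)-2-tert-butyl-5-(propan-2-yl)-1,3-dioxolan-4-one
Product: 6 (2R,5R)-2-tert-butyl-5-(2-oxobutyl)-5-(propan-2-yl)-1,3-dioxolan-4-one
Conditions: NaAuCl4·2H2O (2 mol %), MeCN/H2O (10:1), 50 °C
Reagents that add atoms: water, O
Why: Gold-catalysed alkyne hydration with neighbouring-group participation; the lactone carbonyl oxygen attacks the activated alkyne 5-exo-dig, so oxygen is delivered to the proximal alkyne carbon (future C2).

Step 4
Reactants: 6 (2R,5R)-2-tert-butyl-5-(2-oxobutyl)-5-(propan-2-yl)-1,3-dioxolan-4-one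
Product: 7 (4R)-4-hydroxy-2-methyl-4-(propan-2-yl)cyclopentane-1,3-dione
Conditions: KOt-Bu (2.1 equiv), THF, 0 °C to rt; cold 1 M HCl
Reagents that add atoms: none
Why: Intramolecular Claisen (Dieckmann-type) condensation; the ketone enolate on the ethyl side (C1) attacks the activated lactone carbonyl (C5) 5-exo-trig, the tetrahedral intermediate expels pivalaldehyde, and deprotonation of the 1,3-dione drives the reaction. C4 is not touched.

Step 5
Reactants: 7 (4R)-4-hydroxy-2-methyl-4-(propan-2-yl)cyclopentane-1,3-dione
Product: 8 (5R)-5-hydroxy-3-methoxy-2-methyl-5-(propan-2-yl)cyclopent-2-en-1-one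
Conditions: MeOH, TsOH·H2O (cat.), 3 Å MS, 40 °C
Reagents that add atoms: methanol, CO
Why: Vinylogous esterification under equilibrating conditions; methanol should condense at the carbonyl remote from the quaternary centre (C2), leaving the hindered, hydrogen-bonded C5 carbonyl free for the 1,2-addition.

Step 6
Reactants: 9 3-methylbut-2-enal
Product: 10 (E)-triisopropyl[(3-methylbuta-1,3-dien-1-yl)oxy]silane
Conditions: iPr3SiOTf, Et3N, Et2O, 0 °C to rt
Reagents that add atoms: triisopropylsilyl trifluoromethanesulfonate, CC(C)[Si](OS(=O)(=O)C(F)(F)F)(C(C)C)C(C)C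
Why: Silyl dienol ether formation (O-silylation, then γ-deprotonation of the s-trans oxocarbenium ion) should give the (1E)-diene; this geometry later fixes C10.

Step 7
Reactants: 10 (E)-triisopropyl[(3-methylbuta-1,3-dien-1-yl)oxy]silane; 11 bromoform
Product: 12 rac-{[(E)-2-(2,2-dibromo-1-methylcyclopropyl)ethenyl]oxy}triisopropylsilane
Conditions: KOt-Bu, pentane, −20 to 0 °C
Reagents that add atoms: none
Why: Dibromocarbene [2+1] cycloaddition; the electrophilic carbene should attack the terminal CH2 of the 1-oxydiene (largest HOMO coefficient, developing charge at the tertiary, vinylogously oxygen-stabilised C8) and so add to the 1,1-disubstituted alkene, not to the shielded silyl enol ether. The product is racemic and its configuration is irrelevant.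

Step 8
Reactants: 12 rac-{[(E)-2-(2,2-dibromo-1-methylcyclopropyl)ethenyl]oxy}triisopropylsilane
Product: 14 {[(E)-2-(2-bromo-1-methyl-2-(phenylsulfanyl)cyclopropyl)ethenyl]oxy}triisopropylsilane (racemic diastereomer mixture), via bromolithiocyclopropane 13 (not isolated)
Conditions: n-BuLi, THF/Et2O, −105 °C; then PhSSPh, −105 to −78 °C; aq. NH4Cl
Reagents that add atoms: diphenyl disulfide, c1ccc(SSc2ccccc2)cc1
Why: Bromine–lithium exchange gives a cyclopropylidene carbenoid that is stable at this temperature and is sulfenylated; the diastereomers at C6 are of no consequence.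

Step 9
Reactants: 14 {[(E)-2-(2-bromo-1-methyl-2-(phenylsulfanyl)cyclopropyl)ethenyl]oxy}triisopropylsilane; 8 (5R)-5-hydroxy-3-methoxy-2-methyl-5-(propan-2-yl)cyclopent-2-en-1-one
Product: 18 (4R)-4-hydroxy-2-methyl-3-[2-methyl-1-(phenylsulfanyl)-2-{(E)-2-(triisopropylsilyloxy)ethenyl}cyclopropyl]-4-(propan-2-yl)cyclopent-2-en-1-one (mixture of cyclopropane stereoisomers), via lithiated cyclopropyl sulfide 15 (not isolated), via lithium alkoxide 16 (not isolated), via tertiary carbinol adduct 17 (not isolated)
Conditions: 8, n-BuLi (1.0 equiv), THF, −78 °C; separately 14, n-BuLi (1.05 equiv), THF, −78 °C; combine, −78 to −40 °C; aq. NH4Cl; then PPTS (cat.), wet CH2Cl2, 0 °C to rt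
Reagents that add atoms: water, O
Why: Stork–Danheiser sequence: the compact α-thiocyclopropyllithium (a class of nucleophile that adds well to hindered ketones) adds 1,2 to the only free carbonyl (C5) of the pre-formed alkoxide, and mild aqueous acid hydrolyses the enol ether and eliminates the new tertiary hydroxyl, which transposes the carbonyl to C2 with loss of methanol. No stereocentre needs control, because C5 becomes sp2 and the cyclopropane configuration is levelled in step 10; the alkoxide is kept at −78 °C to prevent retro-aldol opening.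

Step 10
Reactants: 18 (4R)-4-hydroxy-2-methyl-3-[2-methyl-1-(phenylsulfanyl)-2-{(E)-2-(triisopropylsilyloxy)ethenyl}cyclopropyl]-4-(propan-2-yl)cyclopent-2-en-1-one
Product: 19 4β-hydroxy-6-(phenylsulfanyl)-10β-(triisopropylsilyloxy)dauca-5,8-dien-2-one (C1 methyl α; C4 isopropyl α)
Conditions: PhMe (degassed), 2,6-di-tert-butyl-4-methylpyridine (0.2 equiv), sealed base-washed tube, 110 to 150 °C
Reagents that add atoms: none
Why: Thermal [3,3]-sigmatropic divinylcyclopropane–cycloheptadiene (Cope) rearrangement: the C6–C8 cyclopropane bond is cleaved, C1–C10 is formed, and the alkenes move to C5=C6 (vinyl sulfide) and C8=C9. The closest known reaction type is the cycloheptannulation of 3-(2-vinylcyclopropyl)cycloalk-2-enones, including 2-methylcycloalkenones that deliver an angular methyl group next to the ketone. The seven-membered ring is closed by the sigmatropic shift itself through a boat-like transition state with both alkenyl groups endo over the three-membered ring, not by a polar or radical cyclisation. Only cis isomers reach this geometry; the trans isomers and the cis isomers of the wrong facial series should interconvert by reversible homolysis of the C6–C8 bond (radical at C6 stabilised by sulfur and the enone, at C8 by the oxyallyl system), so all stereoisomers of 18 should funnel into one product. C1 is controlled by C4: C8 and its methyl group must lie above or below the cyclopentenone plane right next to C4, they avoid the α-isopropyl group and pass over the small β-hydroxyl, so C10 bonds to the β face of C1 and the methyl group ends up α. C10 is controlled by alkene geometry: in the boat transition state the E substituents of the two termini become cis on the new ring, C2 is the E substituent on C1 by ring constraint and the silyloxy group is E on C10, hence 10β-OSi, trans to the C1 methyl. The step needs the Cope channel to outrun the homodienyl 1,5-hydrogen shift of the trans isomer (C8 methyl cis to the cyclopentenyl group) and the vinylcyclopropane–cyclopentene ring enlargement; the captodative weakening of the C6–C8 bond should make stereomutation and rearrangement faster than both. The hindered pyridine base only scavenges adventitious acid, so neither the silyl enol ether of 18 nor the β-hydroxy ketone of 19 is exposed to acid or to a soluble strong base.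

Step 11
Reactants: 19 4β-hydroxy-6-(phenylsulfanyl)-10β-(triisopropylsilyloxy)dauca-5,8-dien-2-one
Product: 20 6-(phenylsulfanyl)-10β-(triisopropylsilyloxy)dauca-5,8-diene-2α,4β-diol
Conditions: Me4NBH(OAc)3, MeCN/AcOH (1:1), −35 to −20 °C
Reagents that add atoms: none
Why: Hydroxyl-directed reduction of the β-hydroxy ketone (Evans–Saksena reduction); the alkoxyborohydride on the 4β-oxygen delivers hydride across the five-membered ring to the β face of C2, giving the 2α-alcohol trans to O4. C6 is still masked, so the two carbonyls flanking C4 are differentiated.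

Step 12
Reactants: 20 6-(phenylsulfanyl)-10β-(triisopropylsilyloxy)dauca-5,8-diene-2α,4β-diol
Product: 21 2α-(4-methoxybenzyloxy)-6-(phenylsulfanyl)-10β-(triisopropylsilyloxy)dauca-5,8-dien-4β-ol
Conditions: NaH, 4-MeOC6H4CH2Br, Bu4NI (cat.), THF/DMF, 0 °C to rt
Reagents that add atoms: 4-methoxybenzyl bromide, COc1ccc(CBr)cc1
Why: Williamson etherification of the only secondary hydroxyl; the tertiary C4 alkoxide is too hindered to compete, and with no carbonyl at C2 or C6 no retro-aldol pathway exists under base.

Step 13
Reactants: 21 2α-(4-methoxybenzyloxy)-6-(phenylsulfanyl)-10β-(triisopropylsilyloxy)dauca-5,8-dien-4β-ol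
Product: 22 4β-hydroxy-2α-(4-methoxybenzyloxy)-10β-(triisopropylsilyloxy)-5αH-dauc-8-en-6-one
Conditions: HgCl2, CaCO3, MeCN/H2O (4:1), 50 °C; then DBU (0.1 equiv), CH2Cl2, rt
Reagents that add atoms: water, O
Why: Thiophile-assisted hydrolysis of the vinyl sulfide (protonation at C5, thionium ion, hemithioketal) unmasks the C6 ketone. C5 is then epimerisable, and equilibration should give the cis-fused ketone, in which C6 is trans to both the C4 isopropyl group and the C1 methyl group on the cyclopentane and can accept a hydrogen bond from the 4β-hydroxyl.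

Step 14
Reactants: 22 4β-hydroxy-2α-(4-methoxybenzyloxy)-10β-(triisopropylsilyloxy)-5αH-dauc-8-en-6-one
Product: 23 2α-(4-methoxybenzyloxy)-10β-(triisopropylsilyloxy)-5αH-dauc-8-ene-4β,6α-diol
Conditions: Me4NBH(OAc)3, MeCN/AcOH (1:1), −35 to −20 °C
Reagents that add atoms: none
Why: Second hydroxyl-directed (Evans–Saksena) reduction; O4 and C6 are cis on the five-membered ring, so the boron-bound hydride reaches the β face of the C6 carbonyl through a chair-like six-membered transition state and the 6α-alcohol results.

Step 15
Reactants: 23 2α-(4-methoxybenzyloxy)-10β-(triisopropylsilyloxy)-5αH-dauc-8-ene-4β,6α-diol; 24 angelic acid ((Z)-2-methylbut-2-enoic acid)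
Product: 25 6α-(angeloyloxy)-2α-(4-methoxybenzyloxy)-10β-(triisopropylsilyloxy)-5αH-dauc-8-en-4β-ol
Conditions: 24, 2,4,6-Cl3C6H2COCl, Et3N, PhMe, rt; filter; then 23, PhMe, 75 °C
Reagents that add atoms: none
Why: Yamaguchi-type esterification through the mixed anhydride, the standard way to make angelates of hindered alcohols without a nucleophilic acyl-transfer catalyst that would isomerise Z to E. O6 is the only free secondary hydroxyl (O10 silylated, O2 benzylated) and the tertiary O4 does not react.

Step 16
Reactants: 25 6α-(angeloyloxy)-2α-(4-methoxybenzyloxy)-10β-(triisopropylsilyloxy)-5αH-dauc-8-en-4β-ol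
Product: 26 6α-(angeloyloxy)-2α-(4-methoxybenzyloxy)-5αH-dauc-8-ene-4β,10β-diol
Conditions: Bu4NF, AcOH (1:1), THF, 0 °C to rt
Reagents that add atoms: none
Why: Fluoride desilylation of the allylic silyl ether, buffered so that no free alkoxide is present that could attack or shift the angelate; the 4-methoxybenzyl ether is inert.

Step 17
Reactants: 26 6α-(angeloyloxy)-2α-(4-methoxybenzyloxy)-5αH-dauc-8-ene-4β,10β-diol
Product: 27 6α-(angeloyloxy)-8β,9β-epoxy-2α-(4-methoxybenzyloxy)-5αH-daucane-4β,10β-diol
Conditions: VO(acac)2 (5 mol %), t-BuOOH (decane solution), CH2Cl2, 0 °C to rt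
Reagents that add atoms: tert-butyl hydroperoxide, CC(C)(C)OO
Why: Vanadium-catalysed hydroxyl-directed epoxidation of a cyclic allylic alcohol; the metal-bound peroxide is delivered to the face of the 10β-hydroxyl, setting C8 and C9 together. O6 is acylated and cannot compete as a directing group, and the electron-poor angelate alkene is not epoxidised.

Step 18
Reactants: 27 6α-(angeloyloxy)-8β,9β-epoxy-2α-(4-methoxybenzyloxy)-5αH-daucane-4β,10β-diol; 24 angelic acid ((Z)-2-methylbut-2-enoic acid)
Product: 28 6α,10β-bis(angeloyloxy)-8β,9β-epoxy-2α-(4-methoxybenzyloxy)-5αH-daucan-4β-ol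
Conditions: 24, 2,4,6-Cl3C6H2COCl, Et3N, PhMe, rt; filter; then 27, PhMe, 80 °C
Reagents that add atoms: none
Why: Second Yamaguchi-type esterification, now at the only remaining secondary hydroxyl (O10); the pre-formed, filtered mixed anhydride keeps chloride and free base away from the epoxide, and the tertiary O4 does not react.

Step 19
Reactants: 28 6α,10β-bis(angeloyloxy)-8β,9β-epoxy-2α-(4-methoxybenzyloxy)-5αH-daucan-4β-ol
Product: 29 6α,10β-bis(angeloyloxy)-8β,9β-epoxy-5αH-daucane-2α,4β-diol (target)
Conditions: DDQ, CH2Cl2/pH 7 phosphate buffer (10:1), 0 °C to rt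
Reagents that add atoms: none
Why: Oxidative cleavage of the 4-methoxybenzyl ether under buffered neutral conditions, which the epoxide, the tertiary alcohol and the electron-poor angelate alkenes should tolerate.

## Compound list

1 | (R)-2-hydroxy-3-methylbutanoic acid | CC(C)[C@@H](O)C(=O)O | starting material
2 | (2R,5R)-2-tert-butyl-5-(propan-2-yl)-1,3-dioxolan-4-one | O=C1O[C@H](C(C)(C)C)O[C@@H]1C(C)C | intermediate
3 | 1-bromobut-2-yne | CC#CCBr | starting material
4 | lithium (2R)-2-tert-butyl-5-(propan-2-yl)-1,3-dioxol-4-olate, the enolate of 2 (not isolated) | [Li]OC1=C(C(C)C)O[C@@H](C(C)(C)C)O1 | intermediate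
5 | (2R,5R)-5-(but-2-yn-1-yl)-2-tert-butyl-5-(propan-2-yl)-1,3-dioxolan-4-one | O=C1O[C@H](C(C)(C)C)O[C@]1(CC#CC)C(C)C | intermediate
6 | (2R,5R)-2-tert-butyl-5-(2-oxobutyl)-5-(propan-2-yl)-1,3-dioxolan-4-one | O=C1O[C@H](C(C)(C)C)O[C@]1(CC(=O)CC)C(C)C | intermediate
7 | (4R)-4-hydroxy-2-methyl-4-(propan-2-yl)cyclopentane-1,3-dione | CC1C(=O)C[C@@](O)(C(C)C)C1=O | intermediate
8 | (5R)-5-hydroxy-3-methoxy-2-methyl-5-(propan-2-yl)cyclopent-2-en-1-one | COC1=C(C)C(=O)[C@](O)(C(C)C)C1 | intermediate
9 | 3-methylbut-2-enal | CC(C)=CC=O | starting material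
10 | (E)-triisopropyl[(3-methylbuta-1,3-dien-1-yl)oxy]silane | C=C(C)/C=C/O[Si](C(C)C)(C(C)C)C(C)C | intermediate
11 | bromoform | BrC(Br)Br | starting material
12 | rac-{[(E)-2-(2,2-dibromo-1-methylcyclopropyl)ethenyl]oxy}triisopropylsilane | CC1(/C=C/O[Si](C(C)C)(C(C)C)C(C)C)CC1(Br)Br | intermediate
13 | 1-bromo-1-lithio-2-methyl-2-[(E)-2-(triisopropylsilyloxy)ethenyl]cyclopropane (not isolated) | [Li]C1(Br)CC1(C)/C=C/O[Si](C(C)C)(C(C)C)C(C)C | intermediate
14 | {[(E)-2-(2-bromo-1-methyl-2-(phenylsulfanyl)cyclopropyl)ethenyl]oxy}triisopropylsilane (racemic diastereomer mixture) | CC1(/C=C/O[Si](C(C)C)(C(C)C)C(C)C)CC1(Br)Sc1ccccc1 | intermediate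
15 | 1-lithio-2-methyl-1-(phenylsulfanyl)-2-[(E)-2-(triisopropylsilyloxy)ethenyl]cyclopropane (not isolated) | [Li]C1(Sc2ccccc2)CC1(C)/C=C/O[Si](C(C)C)(C(C)C)C(C)C | intermediate
16 | lithium alkoxide of 8 (not isolated) | COC1=C(C)C(=O)[C@](O[Li])(C(C)C)C1 | intermediate
17 | (5R)-3-methoxy-2-methyl-1-[2-methyl-1-(phenylsulfanyl)-2-{(E)-2-(triisopropylsilyloxy)ethenyl}cyclopropyl]-5-(propan-2-yl)cyclopent-2-ene-1,5-diol (formed as its dilithium salt; stereoisomer mixture; not isolated) | COC1=C(C)C(O)(C2(Sc3ccccc3)CC2(C)/C=C/O[Si](C(C)C)(C(C)C)C(C)C)[C@](O)(C(C)C)C1 | intermediate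
18 | (4R)-4-hydroxy-2-methyl-3-[2-methyl-1-(phenylsulfanyl)-2-{(E)-2-(triisopropylsilyloxy)ethenyl}cyclopropyl]-4-(propan-2-yl)cyclopent-2-en-1-one (cyclopropane stereoisomer mixture) | CC1=C(C2(Sc3ccccc3)CC2(C)/C=C/O[Si](C(C)C)(C(C)C)C(C)C)[C@](O)(C(C)C)CC1=O | intermediate
19 | 4β-hydroxy-6-(phenylsulfanyl)-10β-(triisopropylsilyloxy)dauca-5,8-dien-2-one (C1 methyl α, C4 isopropyl α) | C1(Sc3ccccc3)CC(C)=C[C@H](O[Si](C(C)C)(C(C)C)C(C)C)[C@@]2(C)C=1[C@](O)(C(C)C)CC2=O | intermediate
20 | 6-(phenylsulfanyl)-10β-(triisopropylsilyloxy)dauca-5,8-diene-2α,4β-diol | C1(Sc3ccccc3)CC(C)=C[C@H](O[Si](C(C)C)(C(C)C)C(C)C)[C@@]2(C)C=1[C@](O)(C(C)C)C[C@@H]2O | intermediate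
21 | 2α-(4-methoxybenzyloxy)-6-(phenylsulfanyl)-10β-(triisopropylsilyloxy)dauca-5,8-dien-4β-ol | C1(Sc3ccccc3)CC(C)=C[C@H](O[Si](C(C)C)(C(C)C)C(C)C)[C@@]2(C)C=1[C@](O)(C(C)C)C[C@@H]2OCc4ccc(OC)cc4 | intermediate
22 | 4β-hydroxy-2α-(4-methoxybenzyloxy)-10β-(triisopropylsilyloxy)-5αH-dauc-8-en-6-one | O=C1CC(C)=C[C@H](O[Si](C(C)C)(C(C)C)C(C)C)[C@@]2(C)[C@@H]1[C@](O)(C(C)C)C[C@@H]2OCc3ccc(OC)cc3 | intermediate
23 | 2α-(4-methoxybenzyloxy)-10β-(triisopropylsilyloxy)-5αH-dauc-8-ene-4β,6α-diol | O[C@H]1CC(C)=C[C@H](O[Si](C(C)C)(C(C)C)C(C)C)[C@@]2(C)[C@@H]1[C@](O)(C(C)C)C[C@@H]2OCc3ccc(OC)cc3 | intermediate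
24 | angelic acid ((Z)-2-methylbut-2-enoic acid) | C/C=C(/C)C(=O)O | starting material
25 | 6α-(angeloyloxy)-2α-(4-methoxybenzyloxy)-10β-(triisopropylsilyloxy)-5αH-dauc-8-en-4β-ol | C/C=C(/C)C(=O)O[C@H]1CC(C)=C[C@H](O[Si](C(C)C)(C(C)C)C(C)C)[C@@]2(C)[C@@H]1[C@](O)(C(C)C)C[C@@H]2OCc3ccc(OC)cc3 | intermediate
26 | 6α-(angeloyloxy)-2α-(4-methoxybenzyloxy)-5αH-dauc-8-ene-4β,10β-diol | C/C=C(/C)C(=O)O[C@H]1CC(C)=C[C@H](O)[C@@]2(C)[C@@H]1[C@](O)(C(C)C)C[C@@H]2OCc3ccc(OC)cc3 | intermediate
27 | 6α-(angeloyloxy)-8β,9β-epoxy-2α-(4-methoxybenzyloxy)-5αH-daucane-4β,10β-diol | C/C=C(/C)C(=O)O[C@H]1C[C@]2(C)O[C@@H]2[C@H](O)[C@@]3(C)[C@@H]1[C@](O)(C(C)C)C[C@@H]3OCc4ccc(OC)cc4 | intermediate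
28 | 6α,10β-bis(angeloyloxy)-8β,9β-epoxy-2α-(4-methoxybenzyloxy)-5αH-daucan-4β-ol | C/C=C(/C)C(=O)O[C@H]1C[C@]2(C)O[C@@H]2[C@H](OC(=O)/C(C)=C\C)[C@@]3(C)[C@@H]1[C@](O)(C(C)C)C[C@@H]3OCc4ccc(OC)cc4 | intermediate
29 | 6α,10β-bis(angeloyloxy)-8β,9β-epoxy-5αH-daucane-2α,4β-diol, (1S,2S,4R,5S,6S,8S,9R,10R) | C/C=C(/C)C(=O)O[C@H]1C[C@]2(C)O[C@@H]2[C@H](OC(=O)/C(C)=C\C)[C@@]2(C)[C@@H]1[C@](O)(C(C)C)C[C@@H]2O | target

## Step count and least certain steps

Total step count: 19. Longest linear sequence: 16 steps (steps 1–5 and 9–19).

**Step 10 (key step).** The most likely failures are insufficient facial discrimination by C4 in the boat transition state (giving the C1/C10 diastereomeric pair), diversion of the trans cyclopropane isomers into a homodienyl 1,5-hydrogen shift or a ring enlargement if stereomutation is slower than expected, and thermal dehydration of the β-hydroxy ketone that the rearrangement creates. Fallback: reduce and protect before rearranging. Setting out from 18, hydroxyl-directed 1,2-reduction of the enone (Me4NBH(OAc)3) should give the allylic alcohol F1, NaH and 4-methoxybenzyl bromide the 4-methoxybenzyl ether F2, and thermolysis of F2 should give 21 directly, where the route is rejoined (steps 11 and 12 are then not needed). In F2 the 2α-ether next to C1 blocks the α face as a second control element, no β-hydroxy ketone is formed, and the alkene is no longer an acceptor, which closes polar ring-opening channels.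

**Step 9.** The doubly anionic addition to a hindered, deactivated vinylogous-ester carbonyl may be slow, so that retro-aldol opening of the α-alkoxy ketone or proton transfer wins, and in the acid stage ionisation of the 1-(phenylsulfanyl)cyclopropyl carbinol with ring enlargement to a cyclobutanone may compete with elimination. Fallback: mask the tertiary hydroxyl so that a neutral ketone is attacked by a less basic organometallic. Setting out from 8, Me3SiOTf and 2,6-lutidine should give the trimethylsilyl ether F3, the organocerium reagent made from 15 and CeCl3 should add to it to give the monoprotected carbinol F4, and PPTS in wet CH2Cl2 should hydrolyse the enol ether, eliminate and remove the labile tertiary trimethylsilyl group, which returns to the route at 18.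

**Step 13.** During hydrolysis and C5 equilibration the free tertiary β-hydroxyl may be lost by elimination to the conjugated enone or by retro-aldol cleavage of C4–C5, and epimerisation at C5 may stay incomplete. Fallback: mask the carbinol for this stage. Setting out from 21, Et3SiOTf and 2,6-lutidine should give the silyl ether F5, the same hydrolysis and base equilibration the β-silyloxy ketone F6 (no retro-aldol possible), and PPTS in MeOH should remove the tertiary triethylsilyl group selectively to return to 22.

**Step 16.** Cleavage of the hindered silyl ether next to the quaternary C1 may be slow, and under forcing fluoride conditions the angelate may be lost or may migrate from O6. Fallback: change the order so that no ester is present when the silyl ether and the alkene are addressed. Setting out from 23, buffered Bu4NF should give the triol F7, VO(acac)2 and t-BuOOH the epoxy triol F8 (the allylic 10β-hydroxyl is expected to dominate the homoallylic 6α-hydroxyl as the directing group), and esterification of both secondary hydroxyls with two equivalents of the mixed anhydride of 24 rejoins the route at 28.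

**Step 18.** Forcing acylation of the neopentyl O10 may cause Z to E isomerisation to the tiglate, incomplete reaction, or opening of the adjacent epoxide by chloride or carboxylate. Fallback: build the Z alkene on the ester instead of acylating with 24. Setting out from 27, O10 is esterified with 2-[bis(2,2,2-trifluoroethoxy)phosphoryl]propanoic acid (DCC, DMAP) to give the phosphonate ester F9, and a Still–Gennari olefination with acetaldehyde (KN(SiMe3)2, 18-crown-6, THF, −78 °C) should give the Z-2-methylbut-2-enoate and rejoin the route at 28.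

## Further compounds

F1 | step 10 | (1S,4R)-2-methyl-3-[2-methyl-1-(phenylsulfanyl)-2-{(E)-2-(triisopropylsilyloxy)ethenyl}cyclopropyl]-4-(propan-2-yl)cyclopent-2-ene-1,4-diol (2α,4β-diol in route numbering) | CC1=C(C2(Sc3ccccc3)CC2(C)/C=C/O[Si](C(C)C)(C(C)C)C(C)C)[C@](O)(C(C)C)C[C@@H]1O
F2 | step 10 | 4-methoxybenzyl ether of F1 at the secondary hydroxyl | CC1=C(C2(Sc3ccccc3)CC2(C)/C=C/O[Si](C(C)C)(C(C)C)C(C)C)[C@](O)(C(C)C)C[C@@H]1OCc4ccc(OC)cc4
F3 | step 9 | (5R)-3-methoxy-2-methyl-5-(propan-2-yl)-5-(trimethylsilyloxy)cyclopent-2-en-1-one | COC1=C(C)C(=O)[C@](O[Si](C)(C)C)(C(C)C)C1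
F4 | step 9 | (5R)-3-methoxy-2-methyl-1-[2-methyl-1-(phenylsulfanyl)-2-{(E)-2-(triisopropylsilyloxy)ethenyl}cyclopropyl]-5-(propan-2-yl)-5-(trimethylsilyloxy)cyclopent-2-en-1-ol (stereoisomer mixture) | COC1=C(C)C(O)(C2(Sc3ccccc3)CC2(C)/C=C/O[Si](C(C)C)(C(C)C)C(C)C)[C@](O[Si](C)(C)C)(C(C)C)C1
F5 | step 13 | 2α-(4-methoxybenzyloxy)-6-(phenylsulfanyl)-4β-(triethylsilyloxy)-10β-(triisopropylsilyloxy)dauca-5,8-diene | C1(Sc3ccccc3)CC(C)=C[C@H](O[Si](C(C)C)(C(C)C)C(C)C)[C@@]2(C)C=1[C@](O[Si](CC)(CC)CC)(C(C)C)C[C@@H]2OCc4ccc(OC)cc4
F6 | step 13 | 2α-(4-methoxybenzyloxy)-4β-(triethylsilyloxy)-10β-(triisopropylsilyloxy)-5αH-dauc-8-en-6-one | O=C1CC(C)=C[C@H](O[Si](C(C)C)(C(C)C)C(C)C)[C@@]2(C)[C@@H]1[C@](O[Si](CC)(CC)CC)(C(C)C)C[C@@H]2OCc3ccc(OC)cc3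
F7 | step 16 | 2α-(4-methoxybenzyloxy)-5αH-dauc-8-ene-4β,6α,10β-triol | O[C@H]1CC(C)=C[C@H](O)[C@@]2(C)[C@@H]1[C@](O)(C(C)C)C[C@@H]2OCc3ccc(OC)cc3
F8 | step 16 | 8β,9β-epoxy-2α-(4-methoxybenzyloxy)-5αH-daucane-4β,6α,10β-triol | O[C@H]1C[C@]2(C)O[C@@H]2[C@H](O)[C@@]3(C)[C@@H]1[C@](O)(C(C)C)C[C@@H]3OCc4ccc(OC)cc4
F9 | step 18 | 6α-(angeloyloxy)-10β-{2-[bis(2,2,2-trifluoroethoxy)phosphoryl]propanoyloxy}-8β,9β-epoxy-2α-(4-methoxybenzyloxy)-5αH-daucan-4β-ol | C/C=C(/C)C(=O)O[C@H]1C[C@]2(C)O[C@@H]2[C@H](OC(=O)C(C)P(=O)(OCC(F)(F)F)OCC(F)(F)F)[C@@]3(C)[C@@H]1[C@](O)(C(C)C)C[C@@H]3OCc4ccc(OC)cc4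
A1 | alternative 1 | ring-closing metathesis precursor: 8,9-seco diene with O2 as 4-methoxybenzyl ether and O6, O10 as tert-butyldimethylsilyl ethers | C=C[C@H](O[Si](C)(C)C(C)(C)C)[C@@]1(C)[C@@H]([C@H](CC(C)=C)O[Si](C)(C)C(C)(C)C)[C@](O)(C(C)C)C[C@@H]1OCc2ccc(OC)cc2
A2 | alternative 1 | 6α,10β-bis(tert-butyldimethylsilyloxy)-2α-(4-methoxybenzyloxy)-5αH-dauc-8-en-4β-ol | CC(C)(C)[Si](C)(C)O[C@H]1CC(C)=C[C@H](O[Si](C)(C)C(C)(C)C)[C@@]2(C)[C@@H]1[C@](O)(C(C)C)C[C@@H]2OCc3ccc(OC)cc3
A3 | alternative 2 | (S)-terpinen-4-ol ((1S)-4-methyl-1-(propan-2-yl)cyclohex-3-en-1-ol) | CC1=CC[C@](O)(C(C)C)CC1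
A4 | alternative 2 | (R)-5-hydroxy-2-methyl-5-(propan-2-yl)cyclopent-1-ene-1-carbaldehyde | CC1=C(C=O)[C@](O)(C(C)C)CC1
A5 | alternative 3 | (R)-4-hydroxy-2-methyl-4-(propan-2-yl)cyclopent-2-en-1-one | CC1=C[C@](O)(C(C)C)CC1=O
A6 | alternative 3 | cis-hydrindenone Diels–Alder adduct (target atoms C1–C5 and C7–C10; angular methyl α, H5 α, 10β-silyloxy) | C1C(C)=C[C@H](O[Si](C(C)C)(C(C)C)C(C)C)[C@@]2(C)[C@@H]1[C@](O)(C(C)C)CC2=O
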